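The readings come from a simulation for an exercise, and the scatter is random.

Ask where Friday's run stops, and read it from its neighbour: Friday's charge is Wednesday's, and Sunday's run differs from Wednesday's by more substrate at the same partner.

| flask | substrate | partner | free catalyst | time |
|---|---|---|---|---|
| Wednesday's | 0.100 M | 0.110 M | 0.0100 M |  |
| Monday's | 0.0500 M | 0.0600 M | 0.0100 M |  |
| Sunday's | 0.150 M | 0.110 M | 0.0100 M |  |
| Friday's | 0.100 M | 0.110 M | 0.0100 M | 120 min |

| Wednesday's run: time / min | Wednesday's run: [product] / M | Monday's run: time / min | Monday's run: [product] / M | Sunday's run: time / min | Sunday's run: [product] / M |
|---|---|---|---|---|---|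
| 9.2 | 0.0320 | 9.2 | 0.0186 | 9.2 | 0.0327 |
| 18 | 0.0528 | 18 | 0.0289 | 18 | 0.0564 |
| 28 | 0.0655 | 28 | 0.0339 | 28 | 0.0726 |
| 37 | 0.0705 | 37 | 0.0372 | 37 | 0.0808 |
| 46 | 0.0724 | 46 | 0.0375 | 46 | 0.0858 |

(scatter of a reading: 3 × 10⁻⁴ M)

- reaction order in [partner] at the outset, round the charge of the Wednesday's run, defined at two percent of the substrate turned into product
- reaction order in [substrate] at the outset, round the charge of the Wednesday's run, defined at two percent of the substrate turned into product (one fixed amount of product, the same in the runs compared)
- the Monday's run starts with 0.0500 M less of substrate and of partner than the Wednesday's run, and with no product. Compared where both hold the same amount of substrate, once fifteen percent of what the Monday's run was charged with has turned into product, is the Monday's run faster, slower or alike (within a tenth)?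
- product in the Friday's run at 120 min, as a share of the substrate charged

- Overall: substrate + partner -> product, with free catalyst as catalyst.
- Constant volume, constant temperature.
- Readings of a species count what is bound in complexes too.
- "The second partner" is partner.
- An order is taken over about fifteen percent of the charge, up and down.

Take every amount as a fraction of the run's own substrate charge. In Wednesday's run, the rate between the first two readings is 0.0236 min⁻¹ at 42.4% turned. Between the third and fourth readings it is 0.00556 min⁻¹ at 68.0% turned.

Divide the change of rate with time by the rate itself, so that time drops out. This gives the fall, the rate lost per fraction of charge turned, read here as 0.0706 min⁻¹. If the fall holds, the rate reaches zero where the present rate, divided by the fall, has been added to the present fraction.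

Wednesday's last interval stands at 71.4% turned, with a rate of 0.00211 min⁻¹, so my reckoning stops it at 74.4%. Substrate is the limiting reagent in Wednesday's run, yet on this reckoning 25.6% of it stays unturned, so the reckoned stop lies short of what the charge allows.

Sunday's run makes 1.02 times Wednesday's product by the first reading, but its fall is the smaller, at 0.0554 min⁻¹. Because Sunday's run loses less rate per unit of product made, the same reckoning stops it at 1.25 times Wednesday's reckoned product, which is 62.2% of Sunday's larger charge.

If the fall holds, the gap to the stop decays as a first-order process with the fall as its rate constant. Between the last reading and 120 min, hardly any of the gap survives, so I put Friday's run at 74.4%.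

The forecast gives 74% (range 72.5% to 77%), close to mine and reckoned another way from the same run: “Wednesday's tail increments shrink by about 0.38 per interval”. It also gives orders of 0.9 in partner (0.7 to 1.1) and 0 in substrate (−0.2 to 0.2), and calls Monday's run faster.

The flask gives 74.6% for Friday's run, orders of 0.49 in partner and 0.072 in substrate, and Monday's run faster, by these steps:

    free catalyst + substrate ⇌ catalyst-substrate complex, settled at all times (68.50 M⁻¹)
    catalyst-substrate complex + partner ⇌ ternary complex, settled at all times (12.80 M⁻¹)
    ternary complex → product + free catalyst (0.8040 min⁻¹)
    free catalyst + product → spent catalyst + product (4.554 M⁻¹ min⁻¹)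
    free catalyst + impurity → spent catalyst

At equal substrate, at the point asked, Monday's rate is 1.5 times Wednesday's. Take the fall to a run stopping at Friday's share: going from a quarter to half of the charge should take 9.93 min. Wednesday's run took 9.64 min, and Monday's run took 8.21 min.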